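**Retrosynthetic overview**

- The hexamer is cut at its five methylene bridges. Ring A (butyrylfilicinic acid 6) is joined last to a pentamer Mannich base 15 (rings B to F). Each bridge comes from an ortho-quinone methide released from an aryl-CH2NMe2 group.
- The pentamer is grown from ring F with two symmetric building blocks used in excess: the bis(aminomethyl) monomer 11 (bis-electrophile) and the methylene-bis dimer 12 (bis-nucleophile).
- Ring A is not made from an arene. Its gem-dimethyl carbon lies between two enolised carbonyl carbons of a cyclohexane-1,3,5-trione, so it is the α-carbon of an isopropyl ketone and the hydroxy-bearing ring carbon beside it (the one next to the butyryl-bearing carbon) is an ester carbon. A Claisen (Dieckmann) condensation of the enol-ether-masked 3,5-dioxo ester 3 closes this bond; 3 already holds all eight ring-A carbons and all three ring oxygens.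
- Filicinic acid 5 is symmetric, so its two CH positions then take the butyryl group (step 3) and the bridge to ring B (step 11). Ring A is the only ring built (step 2); rings B to F come from phloroglucinol and 2-methylphloroglucinol.

Key step: step 2

Remark: the target has no stereocentre; ring A is an enolised 2-acylcyclohexane-1,3,5-trione, and the SMILES of 4, 5, 6 and 16 each show one tautomer of the same compound.

**Route**

Step 1
Reactants: 1 methyl (E)-3-methoxybut-2-enoate; 2 N-methoxy-N,2-dimethylpropanamide
Product: 3 methyl (E)-3-methoxy-6-methyl-5-oxohept-2-enoate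
Conditions: LiN(i-Pr)2 (LDA, 1.1 equiv), THF, -78 °C; then 2, -78 to -20 °C; aq NH4Cl
Reagents that add atoms: none
Why: Kinetic γ-deprotonation of the β-methoxy enoate (methyl cis to the ester) gives the lithium dienolate, which should be acylated at its γ-carbon by the Weinreb amide in a vinylogous Claisen acylation, the stable N-methoxy-N-methyl chelate preventing over-addition before the quench.

Step 2
Reactants: 3 methyl (E)-3-methoxy-6-methyl-5-oxohept-2-enoate
Product: 5 filicinic acid, via O-methylfilicinic acid 4 (not isolated)
Conditions: NaOMe (3 equiv), MeOH (0.05 M), reflux, N2; then 2 M aq HCl, 60 °C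
Reagents that add atoms: water, O
Why: Proposed new method: NaOMe should equilibrate 3 with all its enolates, and the minor cross-conjugated enolate at the isopropyl methine should attack the ester carbonyl in a Dieckmann-type Claisen condensation, expelling methoxide and joining the gem-dimethyl carbon to the flanking ring carbonyl carbon. The closest known reactions are the Dieckmann cyclisation of δ-keto esters to cyclohexane-1,3-diones (as in the dimedone synthesis) and the Claisen-mode folding of masked triketo esters into acylphloroglucinols; what is new is a tertiary ketone α-carbon as nucleophile beside a more acidic doubly activated CH2. The six-membered ring closes in a 6-(enolendo)-exo-trig mode, for which the (E)-enol ether holds the ester cis to the keto chain, and no stereocentre is formed. The step needs C- over O-acylation and attack from the methine, not from the CH2: the CH2 carbanion could only close a four-membered ring, and the O-methyl mask keeps any O-cyclised 2-pyrone neutral so that methoxide reopens it. Only the carbocycle is drained irreversibly, as the vinylogous carboxylate of 4, whose enol ether the HCl work-up should hydrolyse to the symmetric trione 5.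

Step 3
Reactants: 5 filicinic acid
Product: 6 butyrylfilicinic acid
Conditions: butyryl chloride (1.1 equiv), AlCl3 (3 equiv), PhNO2, 20 to 50 °C; ice, aq HCl
Reagents that add atoms: butyryl chloride, CCCC(=O)Cl
Why: Friedel-Crafts-type C-acylation of the enolised β-triketone at one of its two equivalent CH carbons should stop at the mono-acyl stage because the chelated 2-acyl product is deactivated.

Step 4
Reactants: 7 phloroglucinol
Product: 8 butyrylphloroglucinol
Conditions: butyryl chloride (1.0 equiv), AlCl3 (3 equiv), PhNO2/CH2Cl2, 0 to 40 °C; aq HCl
Reagents that add atoms: butyryl chloride, CCCC(=O)Cl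
Why: Friedel-Crafts acylation of the electron-rich triol should give the mono-ketone, the first acyl group deactivating the ring towards a second.

Step 5
Reactants: 9 2-methylphloroglucinol
Product: 10 1-(2,4,6-trihydroxy-3-methylphenyl)butan-1-one
Conditions: butyryl chloride (1.0 equiv), AlCl3 (3 equiv), PhNO2/CH2Cl2, 0 to 40 °C; aq HCl
Reagents that add atoms: butyryl chloride, CCCC(=O)Cl
Why: Friedel-Crafts acylation at one of the two equivalent free ring positions should give a single regioisomer with one nucleophilic CH left.

Step 6
Reactants: 8 butyrylphloroglucinol
Product: 11 1-[3,5-bis(dimethylaminomethyl)-2,4,6-trihydroxyphenyl]butan-1-one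
Conditions: 37% aq HCHO (2.2 equiv), 40% aq Me2NH (2.5 equiv), EtOH, 0 °C to rt
Reagents that add atoms: formaldehyde, C=O; dimethylamine, CNC
Why: A double Mannich aminomethylation should fill both free ring positions, giving a bis-electrophile precursor with no nucleophilic ring CH.

Step 7
Reactants: 8 butyrylphloroglucinol (two molecules are joined by one formaldehyde carbon)
Product: 12 methylenebis(butyrylphloroglucinol)
Conditions: 8 (4 equiv per HCHO), 37% aq HCHO, 1% aq KOH, 0 °C, 10 min; then dil. HCl
Reagents that add atoms: formaldehyde, C=O; butyrylphloroglucinol 8 (second molecule), CCCC(=O)c1c(O)cc(O)cc1O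
Why: Lederer-Manasse hydroxymethylation of one molecule of 8, loss of water to an ortho-quinone methide and Michael capture by the phenolate of a second molecule of 8 (formaldehyde condensation) should give the symmetric dimer, the excess of 8 stopping the chain there.

Step 8
Reactants: 10 1-(2,4,6-trihydroxy-3-methylphenyl)butan-1-one; 11 bis-Mannich base (4 equiv)
Product: 13 dimer Mannich base of rings F and E
Conditions: 1,4-dioxane, 90 °C, N2 sweep
Reagents that add atoms: none
Why: Thermal retro-Mannich loss of Me2NH from the ortho-hydroxybenzylamine should give an ortho-quinone methide that the single free ring carbon of 10 captures by Michael addition and rearomatisation, the excess of 11 holding the reaction at mono-coupling.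

Step 9
Reactants: 13 dimer Mannich base; 12 methylenebis(butyrylphloroglucinol) (3 equiv)
Product: 14 tetramer of rings F, E, D and C with one free position on ring C
Conditions: 1,4-dioxane, 90 °C, N2 sweep
Reagents that add atoms: none
Why: The same ortho-quinone methide Michael coupling should join 13 (no nucleophilic CH) to one of the two equivalent free positions of 12, the excess of 12 suppressing double alkylation.

Step 10
Reactants: 14 tetramer; 11 bis-Mannich base (4 equiv)
Product: 15 pentamer Mannich base of rings F to B
Conditions: 1,4-dioxane, 90 °C, N2 sweep
Reagents that add atoms: none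
Why: Ortho-quinone methide Michael coupling at the single free position of 14 should install ring B with its second aminomethyl arm intact, the excess of 11 preventing bridging of two tetramers.

Step 11
Reactants: 15 pentamer Mannich base; 6 butyrylfilicinic acid (1.5 equiv)
Product: 16 CNP0309827.0
Conditions: 1,4-dioxane, 90 °C, N2 sweep
Reagents that add atoms: none
Why: The ortho-quinone methide from 15 should be captured by the only free enolic CH of the vinylogous acid 6 (Michael addition), and neither partner can self-condense.

**Compound list**

1 | methyl (E)-3-methoxybut-2-enoate | COC(=O)/C=C(/OC)C | starting material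
2 | N-methoxy-N,2-dimethylpropanamide | CC(C)C(=O)N(C)OC | starting material
3 | methyl (E)-3-methoxy-6-methyl-5-oxohept-2-enoate | COC(=O)/C=C(/OC)CC(=O)C(C)C | intermediate
4 | O-methylfilicinic acid (5-hydroxy-3-methoxy-6,6-dimethylcyclohexa-2,4-dien-1-one) | COC1=CC(=O)C(C)(C)C(O)=C1 | intermediate
5 | filicinic acid (3,5-dihydroxy-4,4-dimethylcyclohexa-2,5-dien-1-one) | CC1(C)C(O)=CC(=O)C=C1O | intermediate
6 | butyrylfilicinic acid (2-butanoyl-3,5-dihydroxy-4,4-dimethylcyclohexa-2,5-dien-1-one) | CCCC(=O)C1=C(O)C(C)(C)C(O)=CC1=O | intermediate
7 | phloroglucinol (benzene-1,3,5-triol) | Oc1cc(O)cc(O)c1 | starting material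
8 | butyrylphloroglucinol, 1-(2,4,6-trihydroxyphenyl)butan-1-one | CCCC(=O)c1c(O)cc(O)cc1O | intermediate
9 | 2-methylphloroglucinol (2-methylbenzene-1,3,5-triol) | Cc1c(O)cc(O)cc1O | starting material
10 | 1-(2,4,6-trihydroxy-3-methylphenyl)butan-1-one | CCCC(=O)c1c(O)cc(O)c(C)c1O | intermediate
11 | 1-[3,5-bis(dimethylaminomethyl)-2,4,6-trihydroxyphenyl]butan-1-one | CCCC(=O)c1c(O)c(CN(C)C)c(O)c(CN(C)C)c1O | intermediate
12 | methylenebis(butyrylphloroglucinol), two butyrylphloroglucinol rings joined by CH2 at position 3 | CCCC(=O)c1c(O)cc(O)c(Cc2c(O)cc(O)c(C(=O)CCC)c2O)c1O | intermediate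
13 | dimer Mannich base: ring F (methyl, butyryl) joined by CH2 to ring E carrying CH2NMe2 | CCCC(=O)c1c(O)c(C)c(O)c(Cc2c(O)c(CN(C)C)c(O)c(C(=O)CCC)c2O)c1O | intermediate
14 | tetramer of rings F, E, D and C, with one free aromatic CH on ring C | CCCC(=O)c1c(O)c(C)c(O)c(Cc2c(O)c(Cc3c(O)c(Cc4c(O)cc(O)c(C(=O)CCC)c4O)c(O)c(C(=O)CCC)c3O)c(O)c(C(=O)CCC)c2O)c1O | intermediate
15 | pentamer Mannich base of rings F to B, with CH2NMe2 on ring B | CCCC(=O)c1c(O)c(C)c(O)c(Cc2c(O)c(Cc3c(O)c(Cc4c(O)c(Cc5c(O)c(CN(C)C)c(O)c(C(=O)CCC)c5O)c(O)c(C(=O)CCC)c4O)c(O)c(C(=O)CCC)c3O)c(O)c(C(=O)CCC)c2O)c1O | intermediate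
16 | CNP0309827.0 | CCCC(=O)C1=C(O)C(C)(C)C(O)=C(Cc2c(O)c(Cc3c(O)c(Cc4c(O)c(Cc5c(O)c(Cc6c(O)c(C)c(O)c(C(=O)CCC)c6O)c(O)c(C(=O)CCC)c5O)c(O)c(C(=O)CCC)c4O)c(O)c(C(=O)CCC)c3O)c(O)c(C(=O)CCC)c2O)C1=O | target

**Summary**

Total step count: 11. Longest linear sequence: 6 steps (steps 4, 6, 8, 9, 10 and 11).

Steps most likely to fail:

1. Step 2 (proposed new method). The ketone may enolise productively only towards the doubly activated CH2, so the chain would rest as its extended enolate or be lost to intermolecular condensation, and the methine would never acylate. The fallback is the known dearomative gem-dimethylation of an acylphloroglucinol. It sets out from compound 8: NaOMe (3 equiv) and iodomethane (2.2 equiv) in MeOH at 0 °C to rt should methylate the phenolate twice at the same free ring carbon and give butyrylfilicinic acid directly, with the mono- and trimethylated by-products removed by chromatography. It comes back to the route at compound 6 and makes no compound outside the list (F0).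

2. Step 10. Both aminomethyl arms of 11 may react, bridging two tetramers, and the existing methylene bridges may redistribute by retro-Michael exchange during long heating of the poorly soluble tetramer. The fallback reverses the polarity and adds one arm at a time. It sets out from compound 14: a Mannich reaction (aq HCHO, Me2NH, EtOH) at its single free position should give the tetramer Mannich base F1. Heating F1 in dioxane with a large excess of cheap 8 should give the pentamer with a free position on ring B, F2. A second Mannich reaction on F2 comes back to the route at compound 15.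

3. Step 11. Release of the ortho-quinone methide from the bulky, strongly hydrogen-bonded pentamer may be slow, so that decomposition and bridge exchange outrun the coupling. The fallback changes the last disconnection from the A–B bridge to the B–C bridge. It sets out from compound 6: heating with excess 11 in dioxane should give the small, more reactive ring A–ring B dimer Mannich base F3. Coupling F3 with tetramer 14 at its single free ring-C position comes back to the route at compound 16.

**Further compounds**

F0 | step 2 | none | none
F1 | step 10 | tetramer Mannich base of rings F, E, D and C, with CH2NMe2 on ring C | CCCC(=O)c1c(O)c(C)c(O)c(Cc2c(O)c(Cc3c(O)c(Cc4c(O)c(CN(C)C)c(O)c(C(=O)CCC)c4O)c(O)c(C(=O)CCC)c3O)c(O)c(C(=O)CCC)c2O)c1O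
F2 | step 10 | pentamer of rings F to B with one free aromatic CH on ring B | CCCC(=O)c1c(O)c(C)c(O)c(Cc2c(O)c(Cc3c(O)c(Cc4c(O)c(Cc5c(O)cc(O)c(C(=O)CCC)c5O)c(O)c(C(=O)CCC)c4O)c(O)c(C(=O)CCC)c3O)c(O)c(C(=O)CCC)c2O)c1O
F3 | step 11 | dimer Mannich base of ring A and ring B, with CH2NMe2 on ring B | CCCC(=O)C1=C(O)C(C)(C)C(O)=C(Cc2c(O)c(CN(C)C)c(O)c(C(=O)CCC)c2O)C1=O
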